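The decision is to follow the reagent in the second phase and to treat the first phase as its receiver.

| flask | starting material | reagent in the second phase | protic impurity | remark | time | volume of the second phase over the first |
|---|---|---|---|---|---|---|
| summer | 0.42 M | 0.95 equiv | 6 mM | run made earlier |  |  |
| winter | 0.66 M | 0.95 equiv | 6 mM | run made earlier |  |  |
| flask | 0.30 M | 0.950 equiv | 6.00 mM |  | 12 min | 1.0 |

| run | time / min | target / % | starting material / % |
|---|---|---|---|
| summer | 1.33 | 40.1 | 57.8 |
| summer | 3.00 | 67.6 | 30.9 |
| summer | 4.00 | 76.7 | 23.0 |
| summer | 6.00 | 84.7 | 14.3 |
| summer | 8.00 | 88.7 | 8.6 |
| winter | 0.500 | 18.4 | 81.4 |
| winter | 1.00 | 33.2 | 65.1 |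
| winter | 2.00 | 54.9 | 44.2 |
| winter | 4.00 | 78.2 | 21.3 |
| winter | 8.00 | 91.3 | 9.4 |

(each reading ± 0.5 percentage points)

- in the second phase: reagent in the second phase; everything else is in the first
- charges count per volume of the first phase; a concentration in a rate is the amount of a species over the volume of its own phase; every rate counts per litre of the first phase
- the earlier runs hold the two phases in the same ratio of volumes as the flask asked about

* amount of target at 12 min, in percent of the starting material charged
* the change that raises the amount of target at 12 min, in percent of the starting material charged most ("none" if none brings more than 2 percentage points) (ash / oak / none)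
* amount of target at 12 min, in percent of the starting material charged, after oak

- ash: doubling the amount of reagent in the second phase, all else as stated
- oak: doubling the transfer coefficient of the reagent in the second phase, all else as stated

The ladder starts at the fast end. Reading target as crossed reagent, the summer run at 3.00 min gives 0.414 /min for the emptying rate, the fraction of the reagent in the second phase crossing per minute. The winter run at 2.00 min gives 0.431 /min. The two readings nearly agree between 0.42 M and 0.66 M, so in these early readings the first phase keeps up and crossing looks like the rate-limiting step.

Next, the summer run's first reading falls 2.1 percentage points short of a full count, near the impurity's share of 1.43 %. My reading is therefore that the impurity takes starting material, 2.00 % in the flask, and that reagent, the limiting reagent, caps target at 95.0 %.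

Then comes crossing itself, 2.41 min per e-fold. The tail runs slower: between 6.00 min and 8.00 min the summer readings give 0.246 /min, less than the early rate.

Going round twice, the early rate to 6.00 min and the tail rate after it, my reckoning leaves 1.90 % of the reagent in the second phase of the flask, so target reaches 93.2 %. Oak can then add 1.8 points up to the cap, while ash lifts the cap to 98.0 %, so I choose ash.

The forecast gives 92.1 % of target, chooses ash and gives 92.9 % after oak, saying “The impurity takes 6 mM of reagent, so the reagent sets a ceiling.” Its ceiling of 93% differs from mine.

The flask gives 91.9 %, and the best change is ash, worth 6.1 points against 1.5 points for oak, which reaches 93.3 %.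

    reagent in the reaction phase ⇌ reagent in the second phase, rate k1*([reagent in the reaction phase] - [reagent in the second phase]/K1) per volume of the first phase (partition coefficient = 2.50, kL = 0.0201 /s)
    starting material + reagent in the reaction phase → target (k = 0.781 /M/s)
    starting material + protic impurity → quenched substrate (k = 1.75 /M/s)

The forecast stands. The flask at 12 min is still short of its cap of 95.0 %, holds 95.0 % of target at 120 min, and at 12.0 min its second phase holds 2.64 % of its own charge against my 1.90 %. In the neighbouring flask, with the same charges read at 3.0 min, the emptying rate leaves 28.8 % of the charge of reagent in the second phase, and that flask holds 28.7 %. Crossed reagent then amounts to 67.6 % of the starting material, of which 2.32 % waits in the reaction phase. That leaves 65.3 %, and the neighbouring flask holds 65.4 % of target.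

All runs stem from a simulated flask with made-up constants, noise included.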